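**Plan**

- Retrosynthetic cuts (octahydroazulene numbering): the allylic C7–O bond (late C–H oxidation); the ester C–O bond; the C2–C3 bond of the cyclopentane, ring CH2 to the isopropyl carbinol carbon (key); the C3–C3a bond (aldol with 2-methylpropanal); and the C1–C8a bond (vinyl conjugate addition). This leaves mirror-symmetric 3,6-dimethylcyclohepta-2,6-dienone.
- Forward order: the seven-membered ring comes first; a three-component conjugate addition/aldol places a vinyl group and a hydroxyisobutyl chain on neighbouring ring carbons; the five-membered ring is closed last; the ester and the allylic hydroxyl follow.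
- Enabling feature: in the cyclisation substrate the isopropyl ketone carbon on one ring carbon and the terminal vinyl carbon on the adjacent quaternary ring carbon are 1,5-related (O=C–CH–C(quaternary)–CH=CH2). An alkyl-metal generated at the vinyl terminus can therefore add 5-exo-trig to the ketone and form the cyclopentane together with its tertiary carbinol carbon.
- Stereochemistry: the quaternary carbon comes from a ligand-controlled copper-catalysed conjugate addition. The ring-fusion CH and the ester-bearing carbon follow by relay (aldol anti to vinyl, then 1,3-syn reduction). The tertiary carbinol is set in the key step by substrate control, with trans fusion enforced by the trans arms. The allylic carbinol is set by a SeO2 ene/[2,3] sequence anti to the ester.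

Key step: step 7

Assumption: 3-methylcyclohept-2-en-1-one is taken as a catalogue compound; the ligand enantiomer in step 3 is the one that gives the S quaternary carbon.

**Route**

Step 1
Reactants: 1 3-methylcyclohept-2-en-1-one
Product: 3 3-methylcyclohepta-2,6-dien-1-one, via silyl dienol ether 2 (not isolated)
Conditions: LiN(i-Pr)2, THF, −78 °C; Me3SiCl; then Pd(OAc)2, MeCN, rt
Reagents that add atoms: none
Why: Saegusa–Ito oxidation: kinetic deprotonation at the α′-CH2 gives the cross-conjugated silyl dienol ether 2, which Pd(OAc)2 converts through an oxa-π-allylpalladium species and β-hydrogen loss into the cross-conjugated dienone; no stereocentre is formed.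

Step 2
Reactants: 3 3-methylcyclohepta-2,6-dien-1-one
Product: 5 3,6-dimethylcyclohepta-2,6-dien-1-one, via silyl enol ether 4 (not isolated)
Conditions: MeMgBr, CuBr·SMe2 (5 mol %), Me3SiCl, THF, −78 °C; then Pd(OAc)2, MeCN, rt
Reagents that add atoms: methylmagnesium bromide, C[Mg]Br
Why: Copper-catalysed 1,4-addition of the Grignard reagent should go to the β-unsubstituted enone arm and Me3SiCl traps the enolate regiospecifically as racemic 4, so that a second Saegusa–Ito oxidation restores the double bond exactly there and gives the mirror-symmetric dienone; the stereocentre of 4 is erased.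

Step 3
Reactants: 5 3,6-dimethylcyclohepta-2,6-dien-1-one; 6 2-methylpropanal
Product: 8 (6S,7R)-6-ethenyl-7-[(1R)-1-hydroxy-2-methylpropyl]-3,6-dimethylcyclohept-2-en-1-one, via aluminium enolate 7 (not isolated)
Conditions: H2C=CHAlMe2 (made from H2C=CHMgBr and Me2AlCl), Cu(MeCN)4PF6 (5 mol %), chiral phosphoramidite ligand (10 mol %), Et2O, −30 °C; then 6, −78 °C; aq. Rochelle salt
Reagents that add atoms: dimethyl(vinyl)aluminium, C=C[Al](C)C
Why: Copper-catalysed asymmetric conjugate addition of an alkenylalane to a β-methyl cycloheptenone (the two enone arms of 5 are homotopic, so only facial selectivity counts) sets the quaternary carbon under ligand control, and the aluminium enolate 7 is trapped in an aldol addition through a closed chair transition state in which the aldehyde should approach anti to the pseudo-axial vinyl group (side chain trans to vinyl, 7R) with the anti carbinol/ring relationship (1′R) expected for an (E)-configured cyclic enolate.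

Step 4
Reactants: 8 (6S,7R)-6-ethenyl-7-[(1R)-1-hydroxy-2-methylpropyl]-3,6-dimethylcyclohept-2-en-1-one
Product: 10 (1S,6S,7R)-6-ethenyl-7-[(1R)-1-hydroxy-2-methylpropyl]-3,6-dimethylcyclohept-2-en-1-ol, via boron chelate 9 (not isolated)
Conditions: Et2BOMe, THF/MeOH 4:1, −78 °C; NaBH4; then MeOH, evaporation
Reagents that add atoms: none
Why: Narasaka–Prasad reduction: the diethylboron chelate 9 of the β-hydroxy enone should be attacked axially by external hydride at the carbonyl carbon (1,2-reduction) to give the 1,3-syn diol, which together with the anti aldol relationship places the new ring hydroxyl trans to the side chain (1S).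

Step 5
Reactants: 10 (1S,6S,7R)-6-ethenyl-7-[(1R)-1-hydroxy-2-methylpropyl]-3,6-dimethylcyclohept-2-en-1-ol
Product: 11 (1R)-1-[(1R,2S,7S)-2-[(tert-butyldimethylsilyl)oxy]-7-ethenyl-4,7-dimethylcyclohept-3-en-1-yl]-2-methylpropan-1-ol
Conditions: t-BuMe2SiCl, imidazole, DMF, 0 °C
Reagents that add atoms: tert-butyldimethylsilyl chloride, CC(C)(C)[Si](C)(C)Cl
Why: Silylation under steric control: the allylic ring hydroxyl, flanked by an sp2 carbon, should react far faster than the side-chain hydroxyl, which lies between an isopropyl group and the ring CH next to the quaternary carbon; no stereocentre changes.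

Step 6
Reactants: 11 (1R)-1-[(1R,2S,7S)-2-[(tert-butyldimethylsilyl)oxy]-7-ethenyl-4,7-dimethylcyclohept-3-en-1-yl]-2-methylpropan-1-ol
Product: 12 1-[(1S,2S,7S)-2-[(tert-butyldimethylsilyl)oxy]-7-ethenyl-4,7-dimethylcyclohept-3-en-1-yl]-2-methylpropan-1-one
Conditions: Dess–Martin periodinane, pyridine, CH2Cl2, 0 °C to rt
Reagents that add atoms: none
Why: Dess–Martin oxidation of the remaining hindered secondary alcohol under buffered, non-basic conditions should give the isopropyl ketone without β-elimination of the silyloxy group or epimerisation of the adjacent ring CH.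

Step 7
Reactants: 12 1-[(1S,2S,7S)-2-[(tert-butyldimethylsilyl)oxy]-7-ethenyl-4,7-dimethylcyclohept-3-en-1-yl]-2-methylpropan-1-one
Product: 14 (3R,3aS,4S,8aS)-6,8a-dimethyl-3-(propan-2-yl)-1,2,3,3a,4,7,8,8a-octahydroazulene-3,4-diol, via bis-silyl ether 13 (not isolated)
Conditions: Cu(OAc)2 (5 mol %), DTBM-SEGPHOS (6 mol %), (MeO)2MeSiH, THF, 40 °C; then Bu4NF, THF, rt
Reagents that add atoms: none
Why: Proposed new method: a phosphine-ligated copper hydride (monovalent copper, formed from Cu(OAc)2 and the silane) should add to the monosubstituted vinyl group with copper on the terminal carbon, and the resulting primary alkylcopper, held five atoms from the ketone carbon, should add to the C=O in a four-centre step to give a tertiary copper alkoxide that the silane converts into silyl ether 13 and fresh copper hydride. The closest known reaction types are the copper-hydride-catalysed anti-Markovnikov hydrofunctionalisation of terminal alkenes and the copper-catalysed reductive or borylative couplings in which an alkene-derived alkylcopper adds to a ketone; new here is the use of an unactivated terminal alkene as pronucleophile for a tethered ketone. The cyclopentane closes in the 5-exo-trig mode (attack at the carbonyl carbon, C=O outside the new ring), and because the two arms are trans on the cycloheptene the ring fusion must be trans. The new tertiary carbinol centre is under substrate control: in the closure the isopropyl group should turn away from the angular methyl group and from the silyloxy-bearing ring carbon, so that oxygen ends cis to the angular methyl group (3R). The step needs hydrocupration to outrun direct hydride reduction of the ketone, which the doubly α-branched ketone and the inert trisubstituted ring alkene should secure, and carbonyl addition to outrun silane hydrogenolysis of the alkylcopper, which the five-membered transition state should favour. Fluoride then removes both silyl groups.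

Step 8
Reactants: 14 (3R,3aS,4S,8aS)-6,8a-dimethyl-3-(propan-2-yl)-1,2,3,3a,4,7,8,8a-octahydroazulene-3,4-diol; 15 4-methoxybenzoyl chloride
Product: 16 (3R,3aS,4S,8aS)-3-hydroxy-6,8a-dimethyl-3-(propan-2-yl)-1,2,3,3a,4,7,8,8a-octahydroazulen-4-yl 4-methoxybenzoate
Conditions: Et3N, DMAP (cat.), CH2Cl2, 0 °C to rt
Reagents that add atoms: none
Why: DMAP-catalysed acylation of the secondary allylic alcohol; the tertiary alcohol next to the isopropyl group should not acylate under these conditions and the carbinol configuration is retained.

Step 9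
Reactants: 16 (3R,3aS,4S,8aS)-3-hydroxy-6,8a-dimethyl-3-(propan-2-yl)-1,2,3,3a,4,7,8,8a-octahydroazulen-4-yl 4-methoxybenzoate
Product: 17 (3R,3aS,4S,7R,8aR)-3,7-dihydroxy-6,8a-dimethyl-3-(propan-2-yl)-1,2,3,3a,4,7,8,8a-octahydroazulen-4-yl 4-methoxybenzoate
Conditions: SeO2 (0.5 equiv), t-BuOOH, CH2Cl2, rt
Reagents that add atoms: selenium dioxide, O=[Se]=O (re-oxidised by tert-butyl hydroperoxide, CC(C)(C)OO)
Why: Selenium dioxide allylic oxidation (ene reaction, then [2,3]-sigmatropic shift) should occur at the ring CH2 on the methyl-bearing end of the trisubstituted alkene, the position SeO2 normally prefers; the ene step should take the alkene face anti to the neighbouring aroyloxy group and the suprafacial [2,3] shift returns oxygen on that same face, giving the 4,7-trans product (7R) with the double bond back in place.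

**Compound list**

1 | 3-methylcyclohept-2-en-1-one | CC1=CC(=O)CCCC1 | starting material
2 | trimethyl[(6-methylcyclohepta-1,6-dien-1-yl)oxy]silane | CC1=CC(O[Si](C)(C)C)=CCCC1 | intermediate
3 | 3-methylcyclohepta-2,6-dien-1-one | CC1=CC(=O)C=CCC1 | intermediate
4 | [(3,6-dimethylcyclohepta-1,6-dien-1-yl)oxy]trimethylsilane (racemic) | CC1CCC(C)=CC(O[Si](C)(C)C)=C1 | intermediate
5 | 3,6-dimethylcyclohepta-2,6-dien-1-one | CC1=CC(=O)C=C(C)CC1 | intermediate
6 | 2-methylpropanal | CC(C)C=O | starting material
7 | dimethylaluminium (6S)-6-ethenyl-3,6-dimethylcyclohepta-1(7),2-dien-1-olate | C=C[C@]1(C)CCC(C)=CC(O[Al](C)C)=C1 | intermediate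
8 | (6S,7R)-6-ethenyl-7-[(1R)-1-hydroxy-2-methylpropyl]-3,6-dimethylcyclohept-2-en-1-one | CC(C)[C@@H](O)[C@@H]1C(=O)C=C(C)CC[C@@]1(C)C=C | intermediate
9 | O-diethylboryl chelate of 8 | CCB(CC)O[C@H](C(C)C)[C@@H]1C(=O)C=C(C)CC[C@@]1(C)C=C | intermediate
10 | (1S,6S,7R)-6-ethenyl-7-[(1R)-1-hydroxy-2-methylpropyl]-3,6-dimethylcyclohept-2-en-1-ol | CC(C)[C@@H](O)[C@@H]1[C@@H](O)C=C(C)CC[C@@]1(C)C=C | intermediate
11 | (1R)-1-[(1R,2S,7S)-2-[(tert-butyldimethylsilyl)oxy]-7-ethenyl-4,7-dimethylcyclohept-3-en-1-yl]-2-methylpropan-1-ol | CC(C)[C@@H](O)[C@@H]1[C@@H](O[Si](C)(C)C(C)(C)C)C=C(C)CC[C@@]1(C)C=C | intermediate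
12 | 1-[(1S,2S,7S)-2-[(tert-butyldimethylsilyl)oxy]-7-ethenyl-4,7-dimethylcyclohept-3-en-1-yl]-2-methylpropan-1-one | CC(C)C(=O)[C@@H]1[C@@H](O[Si](C)(C)C(C)(C)C)C=C(C)CC[C@@]1(C)C=C | intermediate
13 | tert-butyl{[(3R,3aS,4S,8aS)-3-{[dimethoxy(methyl)silyl]oxy}-6,8a-dimethyl-3-(propan-2-yl)-1,2,3,3a,4,7,8,8a-octahydroazulen-4-yl]oxy}dimethylsilane | CC(C)(C)[Si](C)(C)O[C@H]1C=C(C)CC[C@@]2(C)CC[C@@](O[Si](C)(OC)OC)(C(C)C)[C@H]12 | intermediate
14 | (3R,3aS,4S,8aS)-6,8a-dimethyl-3-(propan-2-yl)-1,2,3,3a,4,7,8,8a-octahydroazulene-3,4-diol | O[C@H]1C=C(C)CC[C@@]2(C)CC[C@@](O)(C(C)C)[C@H]12 | intermediate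
15 | 4-methoxybenzoyl chloride | COc1ccc(C(Cl)=O)cc1 | starting material
16 | (3R,3aS,4S,8aS)-3-hydroxy-6,8a-dimethyl-3-(propan-2-yl)-1,2,3,3a,4,7,8,8a-octahydroazulen-4-yl 4-methoxybenzoate | COc1ccc(C(=O)O[C@H]2C=C(C)CC[C@@]3(C)CC[C@@](O)(C(C)C)[C@H]23)cc1 | intermediate
17 | (3R,3aS,4S,7R,8aR)-3,7-dihydroxy-6,8a-dimethyl-3-(propan-2-yl)-1,2,3,3a,4,7,8,8a-octahydroazulen-4-yl 4-methoxybenzoate | COc1ccc(C(=O)O[C@H]2C=C(C)[C@H](O)C[C@@]3(C)CC[C@@](O)(C(C)C)[C@H]23)cc1 | target

**Step count and risks**

Total step count: 9. Longest linear sequence: 9 steps (1 to 17; 6 and 15 are bought).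

Steps most likely to fail:

1. Step 7 (the proposed method). The risk is that silane hydrogenolysis of the alkylcopper (net reduction of vinyl to ethyl), or direct hydride reduction of the ketone, outruns the hindered carbonyl addition. The fallback uses known chemistry, sets out from 11 and returns at 14. The vinyl group is hydroborated with 9-BBN and the borane iodinated in the same flask (NaOMe, I2) to the primary iodide (1R)-1-[(1R,2S,7S)-2-[(tert-butyldimethylsilyl)oxy]-7-(2-iodoethyl)-4,7-dimethylcyclohept-3-en-1-yl]-2-methylpropan-1-ol F1. Dess–Martin oxidation should give the iodo ketone 1-[(1S,2S,7S)-2-[(tert-butyldimethylsilyl)oxy]-7-(2-iodoethyl)-4,7-dimethylcyclohept-3-en-1-yl]-2-methylpropan-1-one F2. A samarium Barbier cyclisation (SmI2, HMPA, THF, −78 °C to rt; divalent samarium converts the iodide into an alkylsamarium that adds 5-exo-trig to the ketone) should close the same bond and give (3R,3aS,4S,8aS)-4-[(tert-butyldimethylsilyl)oxy]-6,8a-dimethyl-3-(propan-2-yl)-1,2,3,3a,4,7,8,8a-octahydroazulen-3-ol F3, and Bu4NF returns to 14.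

2. Step 3. The risk is poor facial selectivity when the enolate is trapped next to the new quaternary carbon (methyl and vinyl differ little in size), or erosion of the anti relationship; either would misdirect the whole relay. The fallback sets out from 5 and returns at 8. The conjugate addition is run alone and quenched with aqueous NH4Cl to give (6R)-6-ethenyl-3,6-dimethylcyclohept-2-en-1-one F4. The side chain is then added in a separate, reagent-controlled boron aldol addition (diisopinocampheylboron triflate of the matched hand, i-Pr2NEt, CH2Cl2, −78 °C; then 6). Enolisation can only occur at the CH2 next to the quaternary carbon, and the face of the (E)-enol borinate is chosen by the boron ligands in a closed chair transition state rather than by the weakly biased ring, which should lead back to 8.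

3. Step 9. The risk is incomplete facial control in the ene step, or over-oxidation to the enone. The fallback sets out from 16 and returns at 17. The crude mixture of allylic oxidation products is oxidised without separation (Dess–Martin periodinane) to the single enone (3R,3aS,4S,8aR)-3-hydroxy-6,8a-dimethyl-7-oxo-3-(propan-2-yl)-1,2,3,3a,4,7,8,8a-octahydroazulen-4-yl 4-methoxybenzoate F5. The carbinol centre is then set by a Corey–Bakshi–Shibata reduction (oxazaborolidine enantiomer chosen to deliver hydride to the face syn to the ester, BH3·SMe2, −40 °C), which returns to 17.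

Further compounds
F1 | step 7 | (1R)-1-[(1R,2S,7S)-2-[(tert-butyldimethylsilyl)oxy]-7-(2-iodoethyl)-4,7-dimethylcyclohept-3-en-1-yl]-2-methylpropan-1-ol | CC(C)[C@@H](O)[C@@H]1[C@@H](O[Si](C)(C)C(C)(C)C)C=C(C)CC[C@@]1(C)CCI
F2 | step 7 | 1-[(1S,2S,7S)-2-[(tert-butyldimethylsilyl)oxy]-7-(2-iodoethyl)-4,7-dimethylcyclohept-3-en-1-yl]-2-methylpropan-1-one | CC(C)C(=O)[C@@H]1[C@@H](O[Si](C)(C)C(C)(C)C)C=C(C)CC[C@@]1(C)CCI
F3 | step 7 | (3R,3aS,4S,8aS)-4-[(tert-butyldimethylsilyl)oxy]-6,8a-dimethyl-3-(propan-2-yl)-1,2,3,3a,4,7,8,8a-octahydroazulen-3-ol | CC(C)(C)[Si](C)(C)O[C@H]1C=C(C)CC[C@@]2(C)CC[C@@](O)(C(C)C)[C@H]12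
F4 | step 3 | (6R)-6-ethenyl-3,6-dimethylcyclohept-2-en-1-one | C=C[C@]1(C)CCC(C)=CC(=O)C1
F5 | step 9 | (3R,3aS,4S,8aR)-3-hydroxy-6,8a-dimethyl-7-oxo-3-(propan-2-yl)-1,2,3,3a,4,7,8,8a-octahydroazulen-4-yl 4-methoxybenzoate | COc1ccc(C(=O)O[C@H]2C=C(C)C(=O)C[C@@]3(C)CC[C@@](O)(C(C)C)[C@H]23)cc1
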